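**Retrosynthetic overview**
1. Target 26 is methyl 6α-angeloyloxy-1β,4α,8α-trihydroxyeudesm-11(13)-en-12-oate; the last bonds made are O6–angeloyl, C4–OH (hydration of a C4=C15 alkene that comes from a C4 ketone) and C11=C13 (methylenation of a C11 keto ester).
2. Key disconnection: ring B is cut at C5–C6 and C7–C8 by a retro-[3+2]. A 5α,8α-oxygen-bridged ring B (7-oxabicyclo[2.2.1]heptane) goes back to a cyclic carbonyl ylide C5–O–C8, made from a ring A α-diazo ketone with a CH2CHO arm on C10, and to the E-alkene C6=C7 of a β-alkoxyvinyl keto ester that already carries O6 and C11–C12.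
3. Enabling feature: in ring B the C8 oxygen and the C5 hydrogen are 1,4-cis (both α), and C5 is next to the oxygenated C4. C5 and C8 can therefore be the two ends of a C4-ketone-stabilised ylide; the bridging oxygen stays as 8α-OH, and the temporary C5–O bond, being α to the C4 ketone, is cut with SmI2. The trans C6–O/C7–C11 pair maps onto the E-alkene.
4. Ring order: ring A comes from 2-methylcyclohex-2-enone (C1 by CBS reduction, C10 by anti conjugate allylation); the temporary oxolane (ylide ring) and ring B close together in the key step; the oxolane is opened afterwards.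

Key step: step 10

Remark: eudesmane numbering is used for all ring positions (ring A: C1–C5 and C10; ring B: C5–C10; side chain C11–C13; C14 on C10, C15 on C4). β is the face of the C10 methyl and α the opposite face; eudesmane names imply 10β-methyl and a 7β side chain. TBS = tert-butyldimethylsilyl, TES = triethylsilyl, PMB = 4-methoxybenzyl. 2-Methylcyclohex-2-en-1-one, 4-methoxybenzyl alcohol, angelic acid and the reagents named are taken as commercial.

Step 1
Reactants: 1 4-methoxybenzyl alcohol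
Product: 2 4-methoxybenzyl vinyl ether
Conditions: Pd(OCOCF3)2 (0.5 mol %), 4,7-diphenyl-1,10-phenanthroline, Et3N, butyl vinyl ether (solvent), 75 °C
Reagents that add atoms: butyl vinyl ether, C=COCCCC
Why: Palladium-catalysed transfer vinylation (vinyl ether exchange) of a primary benzylic alcohol, driven by the large excess of butyl vinyl ether; no stereocentre is involved.

Step 2
Reactants: 2 4-methoxybenzyl vinyl ether
Product: 4 methyl (E)-4-[(4-methoxybenzyl)oxy]-2-oxobut-3-enoate, via chloro ether 3 (not isolated)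
Conditions: ClCOCO2Me, pyridine, CH2Cl2, 0 °C → rt
Reagents that add atoms: methyl chlorooxoacetate, COC(=O)C(=O)Cl
Why: Electrophilic C-acylation of the enol ether at its β-carbon gives chloro ether 3, which loses HCl to pyridine to give the conjugated β-alkoxyvinyl keto ester with the thermodynamically preferred E geometry.

Step 3
Reactants: 5 2-methylcyclohex-2-en-1-one
Product: 6 (R)-2-methylcyclohex-2-en-1-ol
Conditions: (S)-2-methyl-CBS-oxazaborolidine (10 mol %), catecholborane, toluene, −78 °C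
Reagents that add atoms: none
Why: Corey–Bakshi–Shibata reduction, in which the oxazaborolidine-bound borane delivers hydride to one carbonyl face with the alkenyl side acting as the large group, should set the future C1 carbinol as R.

Step 4
Reactants: 6 (R)-2-methylcyclohex-2-en-1-ol
Product: 7 (R)-tert-butyldimethyl[(2-methylcyclohex-2-en-1-yl)oxy]silane
Conditions: TBSCl, imidazole, DMF, rt
Reagents that add atoms: tert-butyldimethylsilyl chloride, CC(C)(C)[Si](C)(C)Cl
Why: Standard silylation of the secondary allylic alcohol protects O1 for the whole route without touching the stereocentre.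

Step 5
Reactants: 7 (R)-tert-butyldimethyl[(2-methylcyclohex-2-en-1-yl)oxy]silane
Product: 8 (R)-4-[(tert-butyldimethylsilyl)oxy]-3-methylcyclohex-2-en-1-one
Conditions: CrO3, 3,5-dimethylpyrazole, CH2Cl2, −20 °C
Reagents that add atoms: chromium trioxide, O=[Cr](=O)=O
Why: Chromium trioxide–dimethylpyrazole allylic oxidation should take the only unhindered allylic methylene (the one next to the CH= end of the trisubstituted alkene) and give the γ-silyloxy enone with the carbonyl at the future C4 and the stereocentre untouched.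

Step 6
Reactants: 8 (R)-4-[(tert-butyldimethylsilyl)oxy]-3-methylcyclohex-2-en-1-one
Product: 9 (3R,4R)-3-allyl-4-[(tert-butyldimethylsilyl)oxy]-3-methyl-1-[(trimethylsilyl)oxy]cyclohex-1-ene
Conditions: allylmagnesium bromide, CuBr·SMe2 (20 mol %), Me3SiCl, THF, −78 °C
Reagents that add atoms: allylmagnesium bromide, C=CC[Mg]Br; chlorotrimethylsilane, C[Si](C)(C)Cl
Why: Copper-catalysed conjugate allylation accelerated by Me3SiCl should add the allyl group to the β,β-disubstituted enone anti to the neighbouring OTBS group, which sets the quaternary C10 (methyl cis to O1) and traps the enolate regiospecifically as the C4–C5 silyl enol ether.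

Step 7
Reactants: 9 (3R,4R)-3-allyl-4-[(tert-butyldimethylsilyl)oxy]-3-methyl-1-[(trimethylsilyl)oxy]cyclohex-1-ene
Product: 11 (3R,4R)-3-allyl-4-[(tert-butyldimethylsilyl)oxy]-3-methyl-2-(trifluoroacetyl)cyclohexan-1-one (ring enol form), via lithium enolate 10 (not isolated)
Conditions: MeLi, THF, 0 °C; then CF3CO2CH2CF3, −78 °C; aq. HCl work-up
Reagents that add atoms: 2,2,2-trifluoroethyl trifluoroacetate, O=C(OCC(F)(F)F)C(F)(F)F
Why: MeLi cleaves the silyl enol ether to the regiodefined lithium enolate 10, which is C-acylated at the hindered C5 by the small, highly electrophilic trifluoroacetate ester (Claisen-type activation for diazo transfer), so that C5 and not C3 becomes the 1,3-dicarbonyl carbon.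

Step 8
Reactants: 11 (3R,4R)-3-allyl-4-[(tert-butyldimethylsilyl)oxy]-3-methyl-2-(trifluoroacetyl)cyclohexan-1-one
Product: 13 2-[(1R,6R)-6-[(tert-butyldimethylsilyl)oxy]-1-methyl-3-oxo-2-(trifluoroacetyl)cyclohexyl]acetaldehyde (ring enol form), via diol 12 (not isolated)
Conditions: OsO4 (2 mol %), NaIO4, 2,6-lutidine, 1,4-dioxane/H2O, rt
Reagents that add atoms: sodium periodate (NaIO4), [Na+].[O-]I(=O)(=O)=O
Why: Lemieux–Johnson oxidation, in which OsO4 dihydroxylates the electron-rich terminal alkene to diol 12 in preference to the electron-poor tetrasubstituted enol double bond and NaIO4 cleaves the diol to the C8 aldehyde.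

Step 9
Reactants: 13 2-[(1R,6R)-6-[(tert-butyldimethylsilyl)oxy]-1-methyl-3-oxo-2-(trifluoroacetyl)cyclohexyl]acetaldehyde
Product: 14 2-[(1R,6R)-6-[(tert-butyldimethylsilyl)oxy]-2-diazo-1-methyl-3-oxocyclohexyl]acetaldehyde
Conditions: 4-acetamidobenzenesulfonyl azide, Et3N, H2O (1 equiv), MeCN, rt
Reagents that add atoms: 4-acetamidobenzenesulfonyl azide, CC(=O)Nc1ccc(cc1)S(=O)(=O)N=[N+]=[N-]
Why: Detrifluoroacetylative Regitz diazo transfer, in which the enolate of the 1,3-dicarbonyl attacks the sulfonyl azide and the trifluoroacetyl group leaves on the sulfonamide nitrogen, puts the diazo group on C5 next to the C4 ketone without touching a stereocentre.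

Step 10
Reactants: 14 2-[(1R,6R)-6-[(tert-butyldimethylsilyl)oxy]-2-diazo-1-methyl-3-oxocyclohexyl]acetaldehyde; 4 methyl (E)-4-[(4-methoxybenzyl)oxy]-2-oxobut-3-enoate
Product: 16 methyl 5α,8α-epoxy-6α-(PMBO)-4,11-dioxo-1β-(TBSO)-13,15-dinoreudesman-12-oate, via carbonyl ylide 15 (not isolated)
Conditions: Rh2(OAc)4 (2 mol %), 4 (3 equiv), benzene, 50 °C, slow addition of 14
Reagents that add atoms: none
Why: Rh2(OAc)4 extrudes N2 from 14 and the aldehyde oxygen adds to the metal-bound carbene carbon C5 (five-membered O–C5 ring closure) to give carbonyl ylide 15, a C4-ketone-stabilised 1,3-dipole with termini C5 and C8, which adds suprafacially across the E-alkene of 4 and so forms C5–C6 and C7–C8, giving ring B as a 5α,8α-oxygen-bridged 7-oxabicyclo[2.2.1]heptane. The closest known reaction type is the tandem carbonyl ylide formation–1,3-dipolar cycloaddition of α-diazo ketones that carry a tethered carbonyl group, run with an electron-poor alkene. The ylide ring closes first by attack of the carbonyl lone pair on the carbene, and ring B and the second oxolane ring then close together in the concerted intermolecular [3+2] step. Facial control at C5 and C8: the alkene bonds to the ylide face anti to C1, which is the face of the C10 methyl, because only this keeps ring A exo (cis-fused) on the emerging oxabicycle, so the oxygen bridge ends α; the E geometry makes O6 and C11 trans, and an endo substituent on C6 would clash with the endo C10 methyl, so the PMB ether sits exo (6α) and the keto ester endo (7β). Regioselectivity follows from polarity matching, the enolate-like C5 terminus bonding to the electrophilic β-carbon C6 of the push–pull alkene and the oxocarbenium-like C8 to C7. The step also needs chemoselectivity for the C=C over the keto C=O of 4 (a deactivated vinylogous carbonate carbonyl) and over ylide dimerisation, which excess 4 and slow addition of 14 should secure.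

Step 11
Reactants: 16 methyl 5α,8α-epoxy-6α-(PMBO)-4,11-dioxo-1β-(TBSO)-13,15-dinoreudesman-12-oate
Product: 17 methyl 5α,8α-epoxy-6α-(PMBO)-4-oxo-1β-(TBSO)-15-noreudesm-11(13)-en-12-oate
Conditions: Ph3PCH3Br, KN(SiMe3)2, THF, −78 °C (ylide preformed); then 16, −78 → −40 °C
Reagents that add atoms: methyltriphenylphosphonium bromide, C[P+](c1ccccc1)(c1ccccc1)c1ccccc1.[Br-]
Why: Wittig methylenation, in which the α-keto ester carbonyl is far more electrophilic and less hindered than the C4 ketone on the quaternary bridgehead, so one equivalent of salt-free ylide at low temperature should convert only C11=O into the C11=C13 alkene before enolisation at C7 can start.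

Step 12
Reactants: 17 methyl 5α,8α-epoxy-6α-(PMBO)-4-oxo-1β-(TBSO)-15-noreudesm-11(13)-en-12-oate
Product: 19 methyl 8α-hydroxy-6α-(PMBO)-4-oxo-1β-(TBSO)-15-noreudesm-11(13)-en-12-oate (5α-H), via samarium enolate 18 (not isolated)
Conditions: SmI2 (2.5 equiv), MeOH, THF, −78 °C; sat. aq. NH4Cl at −78 °C
Reagents that add atoms: none
Why: SmI2 reduction of an α-alkoxy ketone, in which two single-electron transfers to the C4 ketone expel the bridge oxygen from C5 (the C5–O bond is held perpendicular to the carbonyl plane) so that it stays on C8 as the 8α-alkoxide, and samarium enolate 18 is protonated by MeOH at C5 on the α face, anti to the C10 methyl, which is also the thermodynamic trans ring fusion; at −78 °C the acrylate should not be reduced.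

Step 13
Reactants: 19 methyl 8α-hydroxy-6α-(PMBO)-4-oxo-1β-(TBSO)-15-noreudesm-11(13)-en-12-oate
Product: 20 methyl 6α-(PMBO)-4-oxo-1β-(TBSO)-8α-(TESO)-15-noreudesm-11(13)-en-12-oate
Conditions: Et3SiCl, imidazole, DMF, 0 °C → rt
Reagents that add atoms: chlorotriethylsilane, CC[Si](Cl)(CC)CC
Why: Silylation of the only free hydroxyl (8α-OH) under conditions too mild to enolise the β-alkoxy ketone keeps O8 masked for the later acylation of O6.

Step 14
Reactants: 20 methyl 6α-(PMBO)-4-oxo-1β-(TBSO)-8α-(TESO)-15-noreudesm-11(13)-en-12-oate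
Product: 21 methyl 6α-(PMBO)-1β-(TBSO)-8α-(TESO)eudesma-4(15),11(13)-dien-12-oate
Conditions: Zn, CH2Br2, TiCl4 (reagent preformed in THF), CH2Cl2, 0 °C → rt
Reagents that add atoms: dibromomethane, BrCBr
Why: Takai–Lombardo methylenation with the non-basic zinc/titanium methylene reagent should convert the hindered, epimerisable, β-alkoxy C4 ketone into the C4=C15 alkene without elimination, epimerisation at C5 or attack on the ester.

Step 15
Reactants: 21 methyl 6α-(PMBO)-1β-(TBSO)-8α-(TESO)eudesma-4(15),11(13)-dien-12-oate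
Product: 22 methyl 6α-hydroxy-1β-(TBSO)-8α-(TESO)eudesma-4(15),11(13)-dien-12-oate
Conditions: DDQ, CH2Cl2/pH 7 phosphate buffer (10:1), 0 °C
Reagents that add atoms: none
Why: Oxidative cleavage of the PMB ether by DDQ (hydride abstraction and hydrolysis) frees 6α-OH; the silyl ethers, the acrylate and the alkene are inert, and no free hydroxyl is near O6 that could give a benzylidene acetal.

Step 16
Reactants: 22 methyl 6α-hydroxy-1β-(TBSO)-8α-(TESO)eudesma-4(15),11(13)-dien-12-oate
Product: 24 methyl 4α,6α-dihydroxy-1β-(TBSO)-8α-(TESO)eudesm-11(13)-en-12-oate, via organomercurial 23 (not isolated)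
Conditions: Hg(OAc)2, THF/H2O (1:1), rt; then NaBH4, aq. NaOH, 0 °C
Reagents that add atoms: water, O
Why: Markovnikov oxymercuration of the electron-rich 1,1-disubstituted C4=C15 alkene (the acrylate is too electron-poor to be mercurated), with water attacking C4 from the α face because the β (axial) path is blocked by the syn-axial C10 methyl, should give organomercurial 23 with equatorial 4α-OH, and borohydride demercuration turns CH2Hg into the axial 4β-methyl.

Step 17
Reactants: 24 methyl 4α,6α-dihydroxy-1β-(TBSO)-8α-(TESO)eudesm-11(13)-en-12-oate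
Product: 25 methyl 6α-angeloyloxy-4α-hydroxy-1β-(TBSO)-8α-(TESO)eudesm-11(13)-en-12-oate
Conditions: angelic acid, 2,4,6-trichlorobenzoyl chloride, Et3N, toluene, rt; then 24, 80 °C
Reagents that add atoms: angelic acid, C/C=C(/C)C(=O)O
Why: Yamaguchi esterification through the mixed 2,4,6-trichlorobenzoic anhydride acylates the secondary 6α-OH (the tertiary 4α-OH does not react, O8 and O1 are silylated) and, run without a nucleophilic catalyst, should keep the Z geometry of the angeloyl group.

Step 18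
Reactants: 25 methyl 6α-angeloyloxy-4α-hydroxy-1β-(TBSO)-8α-(TESO)eudesm-11(13)-en-12-oate
Product: 26 methyl 6α-angeloyloxy-1β,4α,8α-trihydroxyeudesm-11(13)-en-12-oate (CNP0136844.1)
Conditions: HF·pyridine, pyridine, THF, 0 °C → rt
Reagents that add atoms: none
Why: Buffered HF·pyridine removes both silyl ethers under non-basic conditions, which should avoid acyl migration from O6 to O8 and lactonisation of the γ-hydroxy ester, and gives the target.

**Compound list**
1 | 4-methoxybenzyl alcohol | COc1ccc(CO)cc1 | starting material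
2 | 4-methoxybenzyl vinyl ether | C=COCc1ccc(OC)cc1 | intermediate
3 | methyl 4-chloro-4-[(4-methoxybenzyl)oxy]-2-oxobutanoate (chloro ether, racemic) | COC(=O)C(=O)CC(Cl)OCc1ccc(OC)cc1 | intermediate
4 | methyl (E)-4-[(4-methoxybenzyl)oxy]-2-oxobut-3-enoate | COC(=O)C(=O)/C=C/OCc1ccc(OC)cc1 | intermediate
5 | 2-methylcyclohex-2-en-1-one | CC1=CCCCC1=O | starting material
6 | (R)-2-methylcyclohex-2-en-1-ol | O[C@@H]1CCCC=C1C | intermediate
7 | (R)-tert-butyldimethyl[(2-methylcyclohex-2-en-1-yl)oxy]silane | CC(C)(C)[Si](C)(C)O[C@@H]1CCCC=C1C | intermediate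
8 | (R)-4-[(tert-butyldimethylsilyl)oxy]-3-methylcyclohex-2-en-1-one | O=C1C=C(C)[C@H](O[Si](C)(C)C(C)(C)C)CC1 | intermediate
9 | (3R,4R)-3-allyl-4-[(tert-butyldimethylsilyl)oxy]-3-methyl-1-[(trimethylsilyl)oxy]cyclohex-1-ene | C[Si](C)(C)OC1=C[C@@](C)(CC=C)[C@H](O[Si](C)(C)C(C)(C)C)CC1 | intermediate
10 | lithium (3R,4R)-3-allyl-4-[(tert-butyldimethylsilyl)oxy]-3-methylcyclohex-1-en-1-olate (lithium enolate) | [Li]OC1=C[C@@](C)(CC=C)[C@H](O[Si](C)(C)C(C)(C)C)CC1 | intermediate
11 | (3R,4R)-3-allyl-4-[(tert-butyldimethylsilyl)oxy]-3-methyl-2-(trifluoroacetyl)cyclohexan-1-one, drawn as its ring enol | OC1=C(C(=O)C(F)(F)F)[C@@](C)(CC=C)[C@H](O[Si](C)(C)C(C)(C)C)CC1 | intermediate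
12 | 2,3-dihydroxypropyl analogue of 11 (diol, mixture at the new carbinol) | OC1=C(C(=O)C(F)(F)F)[C@@](C)(CC(O)CO)[C@H](O[Si](C)(C)C(C)(C)C)CC1 | intermediate
13 | 2-[(1R,6R)-6-[(tert-butyldimethylsilyl)oxy]-1-methyl-3-oxo-2-(trifluoroacetyl)cyclohexyl]acetaldehyde, drawn as its ring enol | OC1=C(C(=O)C(F)(F)F)[C@@](C)(CC=O)[C@H](O[Si](C)(C)C(C)(C)C)CC1 | intermediate
14 | 2-[(1R,6R)-6-[(tert-butyldimethylsilyl)oxy]-2-diazo-1-methyl-3-oxocyclohexyl]acetaldehyde | O=C1C(=[N+]=[N-])[C@@](C)(CC=O)[C@H](O[Si](C)(C)C(C)(C)C)CC1 | intermediate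
15 | cyclic carbonyl ylide (C5 carbanion next to the C4 ketone, C5–O–C8 oxonium, ring A fused at C5–C10, 1β-OTBS, 10β-methyl) | O=C1[C-]2[O+]=CC[C@@]2(C)[C@H](O[Si](C)(C)C(C)(C)C)CC1 | intermediate
16 | methyl 5α,8α-epoxy-6α-(4-methoxybenzyloxy)-4,11-dioxo-1β-(tert-butyldimethylsilyloxy)-13,15-dinoreudesman-12-oate (cycloadduct; 6-ether exo, 7-keto ester endo) | COC(=O)C(=O)[C@H]1[C@H](OCc4ccc(OC)cc4)[C@@]32[C@@](C)(C[C@@H]1O3)[C@H](O[Si](C)(C)C(C)(C)C)CCC2=O | intermediate
17 | methyl 5α,8α-epoxy-6α-(4-methoxybenzyloxy)-4-oxo-1β-(tert-butyldimethylsilyloxy)-15-noreudesm-11(13)-en-12-oate | COC(=O)C(=C)[C@H]1[C@H](OCc4ccc(OC)cc4)[C@@]32[C@@](C)(C[C@@H]1O3)[C@H](O[Si](C)(C)C(C)(C)C)CCC2=O | intermediate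
18 | samarium enolate (C4–O–SmI2, C4=C5; 8α-O–SmI2) | COC(=O)C(=C)[C@H]1[C@H](OCc3ccc(OC)cc3)C2=C(O[Sm](I)I)CC[C@@H](O[Si](C)(C)C(C)(C)C)[C@]2(C)C[C@@H]1O[Sm](I)I | intermediate
19 | methyl 8α-hydroxy-6α-(4-methoxybenzyloxy)-4-oxo-1β-(tert-butyldimethylsilyloxy)-15-noreudesm-11(13)-en-12-oate (5α-H, trans-fused) | COC(=O)C(=C)[C@H]1[C@H](OCc3ccc(OC)cc3)[C@@H]2[C@@](C)(C[C@@H]1O)[C@H](O[Si](C)(C)C(C)(C)C)CCC2=O | intermediate
20 | methyl 6α-(4-methoxybenzyloxy)-4-oxo-1β-(tert-butyldimethylsilyloxy)-8α-(triethylsilyloxy)-15-noreudesm-11(13)-en-12-oate | COC(=O)C(=C)[C@H]1[C@H](OCc3ccc(OC)cc3)[C@@H]2[C@@](C)(C[C@@H]1O[Si](CC)(CC)CC)[C@H](O[Si](C)(C)C(C)(C)C)CCC2=O | intermediate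
21 | methyl 6α-(4-methoxybenzyloxy)-1β-(tert-butyldimethylsilyloxy)-8α-(triethylsilyloxy)eudesma-4(15),11(13)-dien-12-oate | COC(=O)C(=C)[C@H]1[C@H](OCc3ccc(OC)cc3)[C@@H]2[C@@](C)(C[C@@H]1O[Si](CC)(CC)CC)[C@H](O[Si](C)(C)C(C)(C)C)CCC2=C | intermediate
22 | methyl 6α-hydroxy-1β-(tert-butyldimethylsilyloxy)-8α-(triethylsilyloxy)eudesma-4(15),11(13)-dien-12-oate | COC(=O)C(=C)[C@H]1[C@H](O)[C@@H]2[C@@](C)(C[C@@H]1O[Si](CC)(CC)CC)[C@H](O[Si](C)(C)C(C)(C)C)CCC2=C | intermediate
23 | organomercurial (4α-hydroxy, 15-acetoxymercurio) | COC(=O)C(=C)[C@H]1[C@H](O)[C@@H]2[C@@](C)(C[C@@H]1O[Si](CC)(CC)CC)[C@H](O[Si](C)(C)C(C)(C)C)CC[C@@]2(C[Hg]OC(C)=O)O | intermediate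
24 | methyl 4α,6α-dihydroxy-1β-(tert-butyldimethylsilyloxy)-8α-(triethylsilyloxy)eudesm-11(13)-en-12-oate | COC(=O)C(=C)[C@H]1[C@H](O)[C@@H]2[C@@](C)(C[C@@H]1O[Si](CC)(CC)CC)[C@H](O[Si](C)(C)C(C)(C)C)CC[C@@]2(C)O | intermediate
25 | methyl 6α-angeloyloxy-4α-hydroxy-1β-(tert-butyldimethylsilyloxy)-8α-(triethylsilyloxy)eudesm-11(13)-en-12-oate | COC(=O)C(=C)[C@H]1[C@H](OC(=O)/C(C)=C\C)[C@@H]2[C@@](C)(C[C@@H]1O[Si](CC)(CC)CC)[C@H](O[Si](C)(C)C(C)(C)C)CC[C@@]2(C)O | intermediate
26 | methyl 6α-angeloyloxy-1β,4α,8α-trihydroxyeudesm-11(13)-en-12-oate (CNP0136844.1) | C=C(C(=O)OC)[C@H]1[C@H](OC(=O)/C(C)=C\C)[C@@H]2[C@@](C)(C[C@@H]1O)[C@H](O)CC[C@@]2(C)O | target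

**Step count and risks**
Total step count: 18. Longest linear sequence: 16 steps (steps 3–18, from 5); steps 1–2 make dipolarophile 4.

Steps most likely to fail:

1. Step 10. The ylide may add across the ketone C=O of 4 instead of its C=C, or, being hindered at C5, may be lost to dimerisation or proton transfer before the alkene traps it. Fallback, from 14 back to 21: the cycloaddition would be run under the same Rh2(OAc)4 conditions with (E)-3-[(4-methoxybenzyl)oxy]prop-2-enenitrile F1, a dipolarophile without a competing carbonyl group, made from 1 and commercial 3-methoxyacrylonitrile by alkoxide-catalysed alkoxy exchange (KOtBu cat., toluene, MeOH distilled off). This should give the 7β-cyano cycloadduct F2. SmI2/MeOH at −78 °C then opens the bridge to the 8α-hydroxy ketone F3, Et3SiCl/imidazole gives the 8α-silyl ether F4, and Zn/CH2Br2/TiCl4 gives the 4-methylene nitrile F5. MeLi followed by mild aqueous acid converts the nitrile into the 7β-acetyl compound F6, KN(SiMe3)2/PhNTf2 at −78 °C gives the kinetic enol triflate F7, and methoxycarbonylation (Pd(OAc)2, PPh3, CO, MeOH, Et3N, DMF) returns to 21. The acrylate is then built after the bridge opening and the C4 methylenation.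

2. Step 17. Acylation of the hindered 6α-hydroxyl at 80 °C may be slower than its lactonisation onto the C12 ester or than Z-to-E isomerisation of the activated angelic acid. Fallback, from 24 back to 25: 24 would be esterified at room temperature with the unhindered 2-[bis(2,2,2-trifluoroethoxy)phosphoryl]propanoic acid (EDC·HCl, DMAP, CH2Cl2) to give the 6α-phosphonopropanoate F10. Still–Gennari olefination with acetaldehyde (KN(SiMe3)2, 18-crown-6, THF, −78 °C) then builds the Z-trisubstituted alkene on the ester already in place and gives 25.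

3. Step 16. Water may attack C4 with poor facial selectivity, or the alkaline borohydride stage may lactonise the 6-hydroxy ester or reduce the acrylate. Fallback, from 22 back to 24: mCPBA (NaHCO3, CH2Cl2, 0 °C) would epoxidise only the electron-rich exocyclic alkene, from the α face (anti to the C10 methyl and syn to 6α-OH), to give the 4α,15-epoxide F8. MgI2 (Et2O, −40 °C) opens it at the primary C15 to the iodohydrin F9, and Bu3SnH/AIBN (benzene, 80 °C) removes the iodine to give 24.

**Further compounds**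
F1 | step 10 | (E)-3-[(4-methoxybenzyl)oxy]prop-2-enenitrile | N#C/C=C/OCc1ccc(OC)cc1
F2 | step 10 | 7β-cyano cycloadduct (5α,8α-epoxy, 6α-OPMB, 4-oxo, 1β-OTBS; nitrile analogue of 16) | N#C[C@H]1[C@H](OCc4ccc(OC)cc4)[C@@]32[C@@](C)(C[C@@H]1O3)[C@H](O[Si](C)(C)C(C)(C)C)CCC2=O
F3 | step 10 | 7β-cyano 8α-hydroxy ketone (nitrile analogue of 19) | N#C[C@H]1[C@H](OCc3ccc(OC)cc3)[C@@H]2[C@@](C)(C[C@@H]1O)[C@H](O[Si](C)(C)C(C)(C)C)CCC2=O
F4 | step 10 | 7β-cyano 8α-triethylsilyl ether (nitrile analogue of 20) | N#C[C@H]1[C@H](OCc3ccc(OC)cc3)[C@@H]2[C@@](C)(C[C@@H]1O[Si](CC)(CC)CC)[C@H](O[Si](C)(C)C(C)(C)C)CCC2=O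
F5 | step 10 | 7β-cyano 4-methylene compound (nitrile analogue of 21) | N#C[C@H]1[C@H](OCc3ccc(OC)cc3)[C@@H]2[C@@](C)(C[C@@H]1O[Si](CC)(CC)CC)[C@H](O[Si](C)(C)C(C)(C)C)CCC2=C
F6 | step 10 | 7β-acetyl 4-methylene compound (methyl ketone) | CC(=O)[C@H]1[C@H](OCc3ccc(OC)cc3)[C@@H]2[C@@](C)(C[C@@H]1O[Si](CC)(CC)CC)[C@H](O[Si](C)(C)C(C)(C)C)CCC2=C
F7 | step 10 | 7β-[1-(trifluoromethylsulfonyloxy)vinyl] compound (enol triflate) | C=C(OS(=O)(=O)C(F)(F)F)[C@H]1[C@H](OCc3ccc(OC)cc3)[C@@H]2[C@@](C)(C[C@@H]1O[Si](CC)(CC)CC)[C@H](O[Si](C)(C)C(C)(C)C)CCC2=C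
F8 | step 16 | 4α,15-epoxide of 22 | COC(=O)C(=C)[C@H]1[C@H](O)[C@@H]2[C@@](C)(C[C@@H]1O[Si](CC)(CC)CC)[C@H](O[Si](C)(C)C(C)(C)C)CC[C@]23CO3
F9 | step 16 | 4α-hydroxy-15-iodo compound (iodohydrin) | COC(=O)C(=C)[C@H]1[C@H](O)[C@@H]2[C@@](C)(C[C@@H]1O[Si](CC)(CC)CC)[C@H](O[Si](C)(C)C(C)(C)C)CC[C@@]2(CI)O
F10 | step 17 | 6α-O-{2-[bis(2,2,2-trifluoroethoxy)phosphoryl]propanoyl} ester of 24 | COC(=O)C(=C)[C@H]1[C@H](OC(=O)C(C)P(=O)(OCC(F)(F)F)OCC(F)(F)F)[C@@H]2[C@@](C)(C[C@@H]1O[Si](CC)(CC)CC)[C@H](O[Si](C)(C)C(C)(C)C)CC[C@@]2(C)O
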